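**Retrosynthetic overview**
1. The target is a 5,7,2',4'-tetrahydroxyflavone whose C8 carries C1''H2–C2''H(isopropenyl)–C3''H2–C4''H2–C5''(OH)Me2, with C2'' (R) as the only stereocentre. Ring A is bought as phloroglucinol and ring B as 2,4-dihydroxybenzaldehyde; the pyranone ring C is the only ring made, and it is made last.
2. Ring C: O1–C2 is formed by 6-endo closure of the C8a hydroxyl onto a ring-A aryl alkynyl ketone. Its C4a–C4 bond comes from a C4a aryllithium and a ring-B arylpropiolic Weinreb amide; a TIPS ether on O5 keeps that oxygen out of the closure.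
3. The isopropenyl group on C2'' comes from a C2''–B bond by Zweifel olefination (retention). The C5'' hydroxyl comes from Mukaiyama hydration of a C4''=C5'' alkene while it is the only alkene present.
4. Feature the strategy rests on: C2''–C3'' is a two-carbon unit between the benzylic C1'' on C8 of ring A and the alkenyl carbon C4'', so it can be a vinyl group on boron. In one palladium-catalysed enantioselective conjunctive coupling the C1'' benzyl group migrates from boron to C2'' and 1-bromo-2-methylpropene is joined to C3'', so C2'' is created bearing boron.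
5. The benzylic boronate comes from phloroglucinol by bis-MOM/TIPS protection, lithiation between the two MOM ethers and one-carbon boronate homologation.

Key step: step 4

Remark: flavone locants are used for the ring positions and C1''–C5'' for the side chain (C1'' = benzylic CH2 on C8, C5'' = carbinol carbon).
Assumption: the (Sp,Sp) antipode of MandyPhos is written for the (R)-boronate; the sense of induction for this benzyl/alkenyl pair is to be confirmed on a model run, and the (Rp,Rp) antipode is used if it proves opposite.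

**Route**

Step 1
Reactants: 1 phloroglucinol
Product: 2 3,5-bis(methoxymethoxy)phenol
Conditions: MOMCl (2.0 equiv), i-Pr2NEt (2.2 equiv), CH2Cl2/DMF, 0 °C → rt; chromatography
Reagents that add atoms: chloromethyl methyl ether, COCCl
Why: Williamson-type O-alkylation of the symmetric triphenol with two equivalents of the hard electrophile should give the bis-ether as the main fraction of a statistical mixture, from which the mono- and tris-ethers are separable.

Step 2
Reactants: 2 3,5-bis(methoxymethoxy)phenol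
Product: 3 [3,5-bis(methoxymethoxy)phenoxy]triisopropylsilane
Conditions: TIPSCl, imidazole, DMF, rt
Reagents that add atoms: chlorotriisopropylsilane, CC(C)[Si](Cl)(C(C)C)C(C)C
Why: Standard silylation of the one free phenol puts a base-stable, acid-tolerant group on the oxygen that becomes O5, and its bulk shields the two ring positions next to it.

Step 3
Reactants: 3 [3,5-bis(methoxymethoxy)phenoxy]triisopropylsilane
Product: 6 2-{[2,6-bis(methoxymethoxy)-4-(triisopropylsilyloxy)phenyl]methyl}-4,4,5,5-tetramethyl-1,3,2-dioxaborolane, via aryllithium 4 (not isolated), via bromomethyl borate complex 5 (not isolated)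
Conditions: n-BuLi, THF, 0 °C; then BrCH2Bpin, −78 °C → rt
Reagents that add atoms: 2-(bromomethyl)-4,4,5,5-tetramethyl-1,3,2-dioxaborolane, BrCB1OC(C)(C)C(C)(C)O1
Why: Directed ortho-metalation occurs at the only position flanked by two MOM ethers, the aryllithium adds to boron, and the aryl group then displaces bromide from the α-carbon by 1,2-shift (Matteson homologation) to give the benzylic boronate.

Step 4
Reactants: 6 2-{[2,6-bis(methoxymethoxy)-4-(triisopropylsilyloxy)phenyl]methyl}-4,4,5,5-tetramethyl-1,3,2-dioxaborolane; 7 vinyl bromide; 8 1-bromo-2-methylprop-1-ene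
Product: 11 2-{(2R)-1-[2,6-bis(methoxymethoxy)-4-(triisopropylsilyloxy)phenyl]-5-methylhex-4-en-2-yl}-4,4,5,5-tetramethyl-1,3,2-dioxaborolane, via vinyllithium 9 (not isolated), via vinyl borate complex 10 (not isolated)
Conditions: 7 (slight excess), t-BuLi (2 equiv per 7), Et2O, −78 °C; add 6, 0 °C → rt; solvent switch to THF; Pd(OAc)2 (2 mol%), (Sp,Sp)-MandyPhos [2,2'-bis(α-dimethylaminobenzyl)-1,1'-bis(diphenylphosphino)ferrocene, 2.4 mol%], 8 (1.2 equiv), KOTf (3 equiv), 60 °C
Reagents that add atoms: none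
Why: Oxidative addition of zerovalent palladium–MandyPhos to bromide 8 and bromide removal by KOTf give a cationic alkenylpalladium species that binds the vinyl group of the four-coordinate boronate 10; the benzyl group (C1'') then migrates from boron to the boron-bearing carbon C2'' anti to palladium while the metal bonds to C3'', and reductive elimination joins C3'' to C4''. The closest known reaction type is the palladium/MandyPhos-catalysed enantioselective conjunctive cross-coupling of vinylboron ate complexes with alkenyl halides or triflates, in which primary alkyl groups migrate; the 2,6-dioxygenated benzyl group is a more hindered member of that class. No ring is closed. The new stereocentre C2'' is fixed by the face of the vinyl group that the chiral bisphosphine–palladium fragment binds, and the anti-periplanar 1,2-shift transfers that choice to carbon. The step needs the metalate shift to outrun direct transmetalation of vinyl or benzyl (Suzuki-type products) and β-hydride loss; the wide-bite-angle ferrocenyl ligand, the triflate salt that takes out inhibiting bromide, and the fact that benzyl is the only carbon group on boron besides vinyl secure this, and the MOM and TIPS ethers are inert to the catalyst.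

Step 5
Reactants: 11 2-{(2R)-1-[2,6-bis(methoxymethoxy)-4-(triisopropylsilyloxy)phenyl]-5-methylhex-4-en-2-yl}-4,4,5,5-tetramethyl-1,3,2-dioxaborolane
Product: 12 (5R)-6-[2,6-bis(methoxymethoxy)-4-(triisopropylsilyloxy)phenyl]-2-methyl-5-(4,4,5,5-tetramethyl-1,3,2-dioxaborolan-2-yl)hexan-2-ol
Conditions: Co(acac)2 (20 mol%), PhSiH3, O2 (1 atm), THF, rt
Reagents that add atoms: dioxygen, O=O
Why: Mukaiyama hydration transfers a hydrogen atom to C4'' of the only alkene and traps the tertiary C5'' radical with oxygen (Markovnikov), leaving the pinacol boronate and the remote C2'' stereocentre untouched, so that the later isopropenyl alkene never has to be distinguished from this one.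

Step 6
Reactants: 12 (5R)-6-[2,6-bis(methoxymethoxy)-4-(triisopropylsilyloxy)phenyl]-2-methyl-5-(4,4,5,5-tetramethyl-1,3,2-dioxaborolan-2-yl)hexan-2-ol
Product: 13 2-{(2R)-1-[2,6-bis(methoxymethoxy)-4-(triisopropylsilyloxy)phenyl]-5-methyl-5-(triethylsilyloxy)hexan-2-yl}-4,4,5,5-tetramethyl-1,3,2-dioxaborolane
Conditions: TESCl, imidazole, DMAP (cat.), DMF, rt → 40 °C
Reagents that add atoms: chlorotriethylsilane, CC[Si](Cl)(CC)CC
Why: Silylation of the unhindered dimethylcarbinol under non-acidic conditions (safe for the MOM ethers) stops the alcohol from quenching the alkenyllithium or tying up boron as a cyclic borate in step 7.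

Step 7
Reactants: 13 2-{(2R)-1-[2,6-bis(methoxymethoxy)-4-(triisopropylsilyloxy)phenyl]-5-methyl-5-(triethylsilyloxy)hexan-2-yl}-4,4,5,5-tetramethyl-1,3,2-dioxaborolane; 14 2-bromopropene
Product: 18 {3,5-bis(methoxymethoxy)-4-[(2R)-5-methyl-2-(prop-1-en-2-yl)-5-(triethylsilyloxy)hexyl]phenoxy}triisopropylsilane, via isopropenyllithium 15 (not isolated), via isopropenyl borate complex 16 (not isolated), via iodoalkyl boronate 17 (not isolated)
Conditions: 14, t-BuLi (2 equiv per 14), THF, −78 °C; add 13, −78 °C; I2 in MeOH, −78 °C; NaOMe in MeOH, −78 °C → rt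
Reagents that add atoms: none
Why: Zweifel olefination: iodination of the alkenyl borate triggers 1,2-migration of the C2'' alkyl group with retention of configuration, and methoxide-induced anti-elimination of boron and iodine gives the 1,1-disubstituted alkene, so the (R) centre set in step 4 is carried over unchanged.

Step 8
Reactants: 18 {3,5-bis(methoxymethoxy)-4-[(2R)-5-methyl-2-(prop-1-en-2-yl)-5-(triethylsilyloxy)hexyl]phenoxy}triisopropylsilane
Product: 19 {2-bromo-3,5-bis(methoxymethoxy)-4-[(2R)-5-methyl-2-(prop-1-en-2-yl)-5-(triethylsilyloxy)hexyl]phenoxy}triisopropylsilane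
Conditions: NBS (1.0 equiv), CH2Cl2, −78 → −40 °C, dark
Reagents that add atoms: N-bromosuccinimide, O=C1CCC(=O)N1Br
Why: Electrophilic aromatic bromination at one of the two equivalent free ring positions (the future C4a) should be far faster than attack on the 1,1-disubstituted alkene because the tri-oxygenated arene is much the stronger nucleophile, and it gives a regiodefined handle where direct deprotonation next to the TIPS ether would be slow.

Step 9
Reactants: 20 2,4-dihydroxybenzaldehyde
Product: 21 2,4-bis(methoxymethoxy)benzaldehyde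
Conditions: MOMCl, i-Pr2NEt, CH2Cl2, 0 °C → rt
Reagents that add atoms: chloromethyl methyl ether, COCCl
Why: Standard MOM protection of both phenols gives groups that survive the organolithium steps and leave together with the ring-A MOM ethers in step 13.

Step 10
Reactants: 21 2,4-bis(methoxymethoxy)benzaldehyde
Product: 22 1-(2,2-dibromoethenyl)-2,4-bis(methoxymethoxy)benzene
Conditions: CBr4, PPh3, Et3N, CH2Cl2, 0 °C
Reagents that add atoms: tetrabromomethane, BrC(Br)(Br)Br
Why: Corey–Fuchs dibromo-olefination (Wittig-type reaction of the dibromomethylene ylide), buffered with amine to protect the MOM ethers, adds the carbon that becomes C3 of the flavone.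

Step 11
Reactants: 22 1-(2,2-dibromoethenyl)-2,4-bis(methoxymethoxy)benzene
Product: 24 3-[2,4-bis(methoxymethoxy)phenyl]-N-methoxy-N-methylprop-2-ynamide, via lithium acetylide 23 (not isolated)
Conditions: n-BuLi (2.1 equiv), THF, −78 °C; then ClC(O)N(OMe)Me, −78 °C → rt
Reagents that add atoms: N-methoxy-N-methylcarbamoyl chloride, CON(C)C(Cl)=O
Why: Second stage of the Corey–Fuchs sequence (bromine–lithium exchange, elimination and deprotonation to the lithium acetylide) followed by acyl substitution on the carbamoyl chloride gives the alkynyl Weinreb amide that carries C2, C3 and C4.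

Step 12
Reactants: 19 {2-bromo-3,5-bis(methoxymethoxy)-4-[(2R)-5-methyl-2-(prop-1-en-2-yl)-5-(triethylsilyloxy)hexyl]phenoxy}triisopropylsilane; 24 3-[2,4-bis(methoxymethoxy)phenyl]-N-methoxy-N-methylprop-2-ynamide
Product: 26 3-[2,4-bis(methoxymethoxy)phenyl]-1-{2,4-bis(methoxymethoxy)-3-[(2R)-5-methyl-2-(prop-1-en-2-yl)-5-(triethylsilyloxy)hexyl]-6-(triisopropylsilyloxy)phenyl}prop-2-yn-1-one, via aryllithium 25 (not isolated)
Conditions: t-BuLi (2.0 equiv), THF, −78 °C; add 24, −78 → −40 °C; AcOH quench at −78 °C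
Reagents that add atoms: none
Why: Bromine–lithium exchange at −78 °C (cold enough that oxygen-to-carbon migration of the TIPS group should not compete) and Weinreb ketone synthesis form the C4a–C4 bond, the chelated tetrahedral adduct preventing over-addition and the cold acidic quench keeping the released amine from adding to the ynone.

Step 13
Reactants: 26 3-[2,4-bis(methoxymethoxy)phenyl]-1-{2,4-bis(methoxymethoxy)-3-[(2R)-5-methyl-2-(prop-1-en-2-yl)-5-(triethylsilyloxy)hexyl]-6-(triisopropylsilyloxy)phenyl}prop-2-yn-1-one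
Product: 28 2-(2,4-dihydroxyphenyl)-7-hydroxy-8-[(2R)-5-hydroxy-5-methyl-2-(prop-1-en-2-yl)hexyl]-5-(triisopropylsilyloxy)-4H-chromen-4-one, via tetrahydroxy ynone 27 (not isolated)
Conditions: HCl (ca. 2 M, aqueous conc. HCl diluted in MeOH–THF), rt → 40 °C, stopped as soon as 27 is consumed
Reagents that add atoms: none
Why: Acid methanolysis removes the four MOM ethers and the TES ether, and the freed C8a hydroxyl then adds 6-endo-dig to the acid-activated ynone (oxa-Michael) to close ring C, which is the only possible mode because O5 is still silylated, the C7 hydroxyl is para to the ketone and the ring-B hydroxyls can reach only the non-electrophilic α-carbon.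

Step 14
Reactants: 28 2-(2,4-dihydroxyphenyl)-7-hydroxy-8-[(2R)-5-hydroxy-5-methyl-2-(prop-1-en-2-yl)hexyl]-5-(triisopropylsilyloxy)-4H-chromen-4-one
Product: 29 2-(2,4-dihydroxyphenyl)-5,7-dihydroxy-8-[(2R)-5-hydroxy-5-methyl-2-(prop-1-en-2-yl)hexyl]-4H-chromen-4-one (CNP0318654.1)
Conditions: TBAF, AcOH, THF, 0 °C → rt
Reagents that add atoms: none
Why: Buffered fluoride desilylation cleaves the aryl TIPS ether at O5 under conditions that leave the isopropenyl group, the tertiary alcohol and the C2'' stereocentre untouched.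

**Compound list**
1 | phloroglucinol | Oc1cc(O)cc(O)c1 | starting material
2 | 3,5-bis(methoxymethoxy)phenol | COCOc1cc(O)cc(OCOC)c1 | intermediate
3 | [3,5-bis(methoxymethoxy)phenoxy]triisopropylsilane | COCOc1cc(O[Si](C(C)C)(C(C)C)C(C)C)cc(OCOC)c1 | intermediate
4 | [2,6-bis(methoxymethoxy)-4-(triisopropylsilyloxy)phenyl]lithium | COCOc1cc(O[Si](C(C)C)(C(C)C)C(C)C)cc(OCOC)c1[Li] | intermediate
5 | lithium [2,6-bis(methoxymethoxy)-4-(triisopropylsilyloxy)phenyl](bromomethyl)(pinacolato)borate | [Li+].BrC[B-]1(OC(C)(C)C(C)(C)O1)c2c(OCOC)cc(O[Si](C(C)C)(C(C)C)C(C)C)cc2OCOC | intermediate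
6 | 2-{[2,6-bis(methoxymethoxy)-4-(triisopropylsilyloxy)phenyl]methyl}-4,4,5,5-tetramethyl-1,3,2-dioxaborolane | COCOc1cc(O[Si](C(C)C)(C(C)C)C(C)C)cc(OCOC)c1CB1OC(C)(C)C(C)(C)O1 | intermediate
7 | vinyl bromide | C=CBr | starting material
8 | 1-bromo-2-methylprop-1-ene | CC(C)=CBr | starting material
9 | vinyllithium | [Li]C=C | intermediate
10 | lithium {[2,6-bis(methoxymethoxy)-4-(triisopropylsilyloxy)phenyl]methyl}(ethenyl)(pinacolato)borate | [Li+].C=C[B-]1(OC(C)(C)C(C)(C)O1)Cc2c(OCOC)cc(O[Si](C(C)C)(C(C)C)C(C)C)cc2OCOC | intermediate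
11 | 2-{(2R)-1-[2,6-bis(methoxymethoxy)-4-(triisopropylsilyloxy)phenyl]-5-methylhex-4-en-2-yl}-4,4,5,5-tetramethyl-1,3,2-dioxaborolane | CC1(C)OB(OC1(C)C)[C@H](CC=C(C)C)Cc1c(OCOC)cc(O[Si](C(C)C)(C(C)C)C(C)C)cc1OCOC | intermediate
12 | (5R)-6-[2,6-bis(methoxymethoxy)-4-(triisopropylsilyloxy)phenyl]-2-methyl-5-(4,4,5,5-tetramethyl-1,3,2-dioxaborolan-2-yl)hexan-2-ol | CC1(C)OB(OC1(C)C)[C@H](CCC(C)(C)O)Cc1c(OCOC)cc(O[Si](C(C)C)(C(C)C)C(C)C)cc1OCOC | intermediate
13 | 2-{(2R)-1-[2,6-bis(methoxymethoxy)-4-(triisopropylsilyloxy)phenyl]-5-methyl-5-(triethylsilyloxy)hexan-2-yl}-4,4,5,5-tetramethyl-1,3,2-dioxaborolane | CC1(C)OB(OC1(C)C)[C@H](CCC(C)(C)O[Si](CC)(CC)CC)Cc1c(OCOC)cc(O[Si](C(C)C)(C(C)C)C(C)C)cc1OCOC | intermediate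
14 | 2-bromopropene | C=C(C)Br | starting material
15 | isopropenyllithium (prop-1-en-2-yllithium) | [Li]C(C)=C | intermediate
16 | lithium (prop-1-en-2-yl)(pinacolato)borate of 13, boron on C2'' (R) | [Li+].C=C(C)[B-]1(OC(C)(C)C(C)(C)O1)[C@H](CCC(C)(C)O[Si](CC)(CC)CC)Cc2c(OCOC)cc(O[Si](C(C)C)(C(C)C)C(C)C)cc2OCOC | intermediate
17 | 2-{(3R)-4-[2,6-bis(methoxymethoxy)-4-(triisopropylsilyloxy)phenyl]-1-iodo-2-methyl-3-[3-methyl-3-(triethylsilyloxy)butyl]butan-2-yl}-4,4,5,5-tetramethyl-1,3,2-dioxaborolane (both epimers at the boron-bearing carbon) | ICC(C)(B1OC(C)(C)C(C)(C)O1)[C@H](CCC(C)(C)O[Si](CC)(CC)CC)Cc2c(OCOC)cc(O[Si](C(C)C)(C(C)C)C(C)C)cc2OCOC | intermediate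
18 | {3,5-bis(methoxymethoxy)-4-[(2R)-5-methyl-2-(prop-1-en-2-yl)-5-(triethylsilyloxy)hexyl]phenoxy}triisopropylsilane | C=C(C)[C@H](CCC(C)(C)O[Si](CC)(CC)CC)Cc1c(OCOC)cc(O[Si](C(C)C)(C(C)C)C(C)C)cc1OCOC | intermediate
19 | {2-bromo-3,5-bis(methoxymethoxy)-4-[(2R)-5-methyl-2-(prop-1-en-2-yl)-5-(triethylsilyloxy)hexyl]phenoxy}triisopropylsilane | C=C(C)[C@H](CCC(C)(C)O[Si](CC)(CC)CC)Cc1c(OCOC)cc(O[Si](C(C)C)(C(C)C)C(C)C)c(Br)c1OCOC | intermediate
20 | 2,4-dihydroxybenzaldehyde | O=Cc1ccc(O)cc1O | starting material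
21 | 2,4-bis(methoxymethoxy)benzaldehyde | COCOc1ccc(C=O)c(OCOC)c1 | intermediate
22 | 1-(2,2-dibromoethenyl)-2,4-bis(methoxymethoxy)benzene | COCOc1ccc(C=C(Br)Br)c(OCOC)c1 | intermediate
23 | lithium [2,4-bis(methoxymethoxy)phenyl]acetylide | COCOc1ccc(C#C[Li])c(OCOC)c1 | intermediate
24 | 3-[2,4-bis(methoxymethoxy)phenyl]-N-methoxy-N-methylprop-2-ynamide | COCOc1ccc(C#CC(=O)N(C)OC)c(OCOC)c1 | intermediate
25 | {2,4-bis(methoxymethoxy)-3-[(2R)-5-methyl-2-(prop-1-en-2-yl)-5-(triethylsilyloxy)hexyl]-6-(triisopropylsilyloxy)phenyl}lithium | C=C(C)[C@H](CCC(C)(C)O[Si](CC)(CC)CC)Cc1c(OCOC)cc(O[Si](C(C)C)(C(C)C)C(C)C)c([Li])c1OCOC | intermediate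
26 | 3-[2,4-bis(methoxymethoxy)phenyl]-1-{2,4-bis(methoxymethoxy)-3-[(2R)-5-methyl-2-(prop-1-en-2-yl)-5-(triethylsilyloxy)hexyl]-6-(triisopropylsilyloxy)phenyl}prop-2-yn-1-one | C=C(C)[C@H](CCC(C)(C)O[Si](CC)(CC)CC)Cc1c(OCOC)cc(O[Si](C(C)C)(C(C)C)C(C)C)c(C(=O)C#Cc2ccc(OCOC)cc2OCOC)c1OCOC | intermediate
27 | 1-{2,4-dihydroxy-3-[(2R)-5-hydroxy-5-methyl-2-(prop-1-en-2-yl)hexyl]-6-(triisopropylsilyloxy)phenyl}-3-(2,4-dihydroxyphenyl)prop-2-yn-1-one | C=C(C)[C@H](CCC(C)(C)O)Cc1c(O)cc(O[Si](C(C)C)(C(C)C)C(C)C)c(C(=O)C#Cc2ccc(O)cc2O)c1O | intermediate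
28 | 2-(2,4-dihydroxyphenyl)-7-hydroxy-8-[(2R)-5-hydroxy-5-methyl-2-(prop-1-en-2-yl)hexyl]-5-(triisopropylsilyloxy)-4H-chromen-4-one | C=C(C)[C@H](CCC(C)(C)O)Cc1c(O)cc(O[Si](C(C)C)(C(C)C)C(C)C)c2c(=O)cc(-c3ccc(O)cc3O)oc12 | intermediate
29 | 2-(2,4-dihydroxyphenyl)-5,7-dihydroxy-8-[(2R)-5-hydroxy-5-methyl-2-(prop-1-en-2-yl)hexyl]-4H-chromen-4-one | C=C(C)[C@H](CCC(C)(C)O)Cc1c(O)cc(O)c2c(=O)cc(-c3ccc(O)cc3O)oc12 | target

**Step count**
Total: 14 steps. Longest linear sequence: 11 steps (steps 1–8, then 12–14); the ring-B branch (steps 9–11) joins at step 12.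

**Steps most likely to fail, with fallbacks**

Step 4 (conjunctive coupling). The metalate shift of the hindered, electron-rich benzyl group may be slow, so that direct transmetalation or β-hydride loss takes over, or facial selectivity at C2'' may be poor. The fallback is a sparteine-mediated lithiation–borylation, which makes only the C1''–C2'' bond under reagent control. It sets out from 6. Commercial 4-methylpent-3-en-1-ol is esterified with 2,4,6-triisopropylbenzoyl chloride (Et3N, DMAP) to 4-methylpent-3-en-1-yl 2,4,6-triisopropylbenzoate F1. Deprotonation with s-BuLi/(−)-sparteine in Et2O at −78 °C removes the pro-S hydrogen and gives the configurationally stable (S)-1-lithio-4-methylpent-3-en-1-yl 2,4,6-triisopropylbenzoate F2. Addition of 6 gives, with retention, the lithium borate complex F3. On warming, the benzyl group migrates with inversion and expels the carboxylate, which should deliver the (R)-boronate; the fallback comes back to the route at 11.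

Step 12 (aryllithium acylation). Addition of the doubly ortho-substituted aryllithium to the amide may be sluggish, which would let silyl migration, protonation or amine conjugate addition compete. The fallback sets out from 19 and moves the nucleophile onto the unhindered partner. Aryllithium 25 is trapped at −78 °C with DMF, a small and fast electrophile, to give 2,4-bis(methoxymethoxy)-3-[(2R)-5-methyl-2-(prop-1-en-2-yl)-5-(triethylsilyloxy)hexyl]-6-(triisopropylsilyloxy)benzaldehyde F4. Lithium acetylide 23 (from 22 and n-BuLi) is added at −78 °C with a cold quench to give the propargylic alcohol 3-[2,4-bis(methoxymethoxy)phenyl]-1-{2,4-bis(methoxymethoxy)-3-[(2R)-5-methyl-2-(prop-1-en-2-yl)-5-(triethylsilyloxy)hexyl]-6-(triisopropylsilyloxy)phenyl}prop-2-yn-1-ol F5 as a mixture of carbinol epimers. Oxidation with MnO2 in CH2Cl2 comes back to the route at 26.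

Step 13 (acid deprotection and ring closure). Protic acid may add the C7 hydroxyl across the isopropenyl group, ionise the tertiary carbinol, or strip the O5 silyl group before ring C has closed, which would allow closure through O5. The fallback sets out from 26 and avoids protic acid. The aryl MOM ethers are cleaved with TMSOTf/2,2'-bipyridyl in MeCN at 0 °C followed by water, which should leave the TES and TIPS ethers in place and give 1-{2,4-dihydroxy-3-[(2R)-5-methyl-2-(prop-1-en-2-yl)-5-(triethylsilyloxy)hexyl]-6-(triisopropylsilyloxy)phenyl}-3-(2,4-dihydroxyphenyl)prop-2-yn-1-one F6. Catalytic DMAP in DMF then effects the 6-endo closure to 2-(2,4-dihydroxyphenyl)-7-hydroxy-8-[(2R)-5-methyl-2-(prop-1-en-2-yl)-5-(triethylsilyloxy)hexyl]-5-(triisopropylsilyloxy)-4H-chromen-4-one F7. TBAF/AcOH removes both silyl groups, and the fallback comes back to the route at 29.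

**Further compounds**
F1 | step 4 | 4-methylpent-3-en-1-yl 2,4,6-triisopropylbenzoate | CC(C)=CCCOC(=O)c1c(C(C)C)cc(C(C)C)cc1C(C)C
F2 | step 4 | (S)-1-lithio-4-methylpent-3-en-1-yl 2,4,6-triisopropylbenzoate (as its (−)-sparteine complex) | [Li][C@@H](CC=C(C)C)OC(=O)c1c(C(C)C)cc(C(C)C)cc1C(C)C
F3 | step 4 | lithium {[2,6-bis(methoxymethoxy)-4-(triisopropylsilyloxy)phenyl]methyl}[(1S)-4-methyl-1-(2,4,6-triisopropylbenzoyloxy)pent-3-en-1-yl](pinacolato)borate | [Li+].COCOc1cc(O[Si](C(C)C)(C(C)C)C(C)C)cc(OCOC)c1C[B-]2(OC(C)(C)C(C)(C)O2)[C@@H](CC=C(C)C)OC(=O)c3c(C(C)C)cc(C(C)C)cc3C(C)C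
F4 | step 12 | 2,4-bis(methoxymethoxy)-3-[(2R)-5-methyl-2-(prop-1-en-2-yl)-5-(triethylsilyloxy)hexyl]-6-(triisopropylsilyloxy)benzaldehyde | C=C(C)[C@H](CCC(C)(C)O[Si](CC)(CC)CC)Cc1c(OCOC)cc(O[Si](C(C)C)(C(C)C)C(C)C)c(C=O)c1OCOC
F5 | step 12 | 3-[2,4-bis(methoxymethoxy)phenyl]-1-{2,4-bis(methoxymethoxy)-3-[(2R)-5-methyl-2-(prop-1-en-2-yl)-5-(triethylsilyloxy)hexyl]-6-(triisopropylsilyloxy)phenyl}prop-2-yn-1-ol (carbinol epimers) | C=C(C)[C@H](CCC(C)(C)O[Si](CC)(CC)CC)Cc1c(OCOC)cc(O[Si](C(C)C)(C(C)C)C(C)C)c(C(O)C#Cc2ccc(OCOC)cc2OCOC)c1OCOC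
F6 | step 13 | 1-{2,4-dihydroxy-3-[(2R)-5-methyl-2-(prop-1-en-2-yl)-5-(triethylsilyloxy)hexyl]-6-(triisopropylsilyloxy)phenyl}-3-(2,4-dihydroxyphenyl)prop-2-yn-1-one | C=C(C)[C@H](CCC(C)(C)O[Si](CC)(CC)CC)Cc1c(O)cc(O[Si](C(C)C)(C(C)C)C(C)C)c(C(=O)C#Cc2ccc(O)cc2O)c1O
F7 | step 13 | 2-(2,4-dihydroxyphenyl)-7-hydroxy-8-[(2R)-5-methyl-2-(prop-1-en-2-yl)-5-(triethylsilyloxy)hexyl]-5-(triisopropylsilyloxy)-4H-chromen-4-one | C=C(C)[C@H](CCC(C)(C)O[Si](CC)(CC)CC)Cc1c(O)cc(O[Si](C(C)C)(C(C)C)C(C)C)c2c(=O)cc(-c3ccc(O)cc3O)oc12
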